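The anhydride is reached by oxidising C5 of a 3-alkyl-4-methylfuran-2(5H)-one, so everything rests on building that butenolide from an acyclic alkynol. The key step exploits the tetrasubstituted C3=C4 bond of the five-membered ring, with CH3 on C4 and the C2 carbonyl on chain-bearing C3: methyl and CO2 are delivered anti across the triple bond of a propargylic alcohol, whose CH2O carbon becomes C5 and whose oxygen becomes O1, and the lactone closes on acidification. The precursor is (S)-nonadec-2-yne-1,18-diol, with the remote carbinol left free; it comes from 1-pentadecyne and (S)-propylene oxide by epoxide opening, alkyne zipper and hydroxymethylation. Acetylation and oxidation via the 2-silyloxyfuran finish the route.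

Key step: step 4

Remark: the carbinol carbon of the target is (S); it is bought in with (S)-propylene oxide and no later step makes or breaks a bond at it. Salts that differ from a numbered compound only by removal of an acidic proton (alkynides, alkoxides) are counted as that compound.

Step 1
Reactants: 1 pentadec-1-yne; 2 (S)-2-methyloxirane [(S)-propylene oxide]
Product: 3 (S)-octadec-4-yn-2-ol
Conditions: 1, n-BuLi, THF, −78 °C; BF3·OEt2; then 2, −78 °C; then H2O
Reagents that add atoms: none
Why: BF3-promoted epoxide opening by a lithium alkynide (Yamaguchi–Hirao alkynylation): SN2 attack occurs at the unsubstituted CH2 of 2, so the oxygen-bearing carbon keeps its configuration and appears as the (S)-carbinol of 3.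

Step 2
Reactants: 3 (S)-octadec-4-yn-2-ol
Product: 4 (S)-octadec-17-yn-2-ol
Conditions: KH (5 equiv), H2N(CH2)3NH2, THF, 0 °C → rt; then H2O
Reagents that add atoms: none
Why: alkyne zipper reaction: reversible propargylic deprotonation–reprotonation through allenes walks the triple bond along the chain until it is drained as the terminal potassium acetylide, and the walk cannot pass C2 because the C–H next to the alkoxide is not removed, so the (S)-centre survives.

Step 3
Reactants: 4 (S)-octadec-17-yn-2-ol; 5 paraformaldehyde
Product: 6 (S)-nonadec-2-yne-1,18-diol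
Conditions: n-BuLi (2.2 equiv), THF, −78 → 0 °C; (CH2O)n, 0 °C → rt; then H2O
Reagents that add atoms: paraformaldehyde 5, as formaldehyde (C=O)
Why: 1,2-addition of the alkynyllithium (the secondary hydroxyl rides along as its lithium alkoxide) to monomeric formaldehyde released from paraformaldehyde; no stereocentre is formed.

Step 4
Reactants: 6 (S)-nonadec-2-yne-1,18-diol; 7 methylmagnesium bromide; 8 carbon dioxide
Product: 11 (S)-3-(15-hydroxyhexadecyl)-4-methylfuran-2(5H)-one, via oxamagnesacycle 9 (not isolated), via hydroxy acid 10 (not isolated)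
Conditions: MeMgBr (4.5 equiv), CuI (15 mol%), Et2O/toluene, −10 °C → rt; CO2 (dry gas), −20 °C → rt; 2 M HCl, rt
Reagents that add atoms: methylmagnesium bromide 7 (C[Mg]Br); carbon dioxide 8 (O=C=O)
Why: MeMgBr first converts both hydroxyls into magnesium alkoxides, and the methylcopper species formed with CuI then adds across the triple bond under direction of the propargylic alkoxide, placing methyl on C2 of the alkynol and the metal on C3 from the opposite face, so that chelate 9 results after transmetalation to magnesium. The closest known reaction type is the copper-catalysed anti-carbomagnesiation of 2-alkyn-1-ols with carboxylative trapping of the vinylmagnesium to a butenolide. CO2 inserts into the C3–Mg bond with retention of the olefin geometry, and on acidification the cis CH2OH and CO2H groups of 10 close the only new ring by 5-exo-trig acyl substitution (lactonisation). No stereocentre is formed, and the remote (S)-carbinol rides through as its magnesium alkoxide, any carbonate formed there losing CO2 again on acidification. The step needs regioselectivity (methyl to C2, carboxyl to C3) and anti addition, and both are secured by the five-membered O–Mg–C3 chelate, which also fixes the Z geometry that ring closure requires.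

Step 5
Reactants: 11 (S)-3-(15-hydroxyhexadecyl)-4-methylfuran-2(5H)-one
Product: 12 (S)-16-(4-methyl-2-oxo-2,5-dihydrofuran-3-yl)hexadecan-2-yl acetate
Conditions: Ac2O, pyridine, DMAP (cat.), CH2Cl2, rt
Reagents that add atoms: acetic anhydride (CC(=O)OC(C)=O)
Why: DMAP-catalysed acylation (nucleophilic catalysis) of the secondary hydroxyl; the C–O bond of the carbinol is not broken, so (S) is kept.

Step 6
Reactants: 12 (S)-16-(4-methyl-2-oxo-2,5-dihydrofuran-3-yl)hexadecan-2-yl acetate
Product: 13 (S)-16-[4-methyl-2-(triisopropylsilyloxy)furan-3-yl]hexadecan-2-yl acetate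
Conditions: TIPSOTf (1.2 equiv), Et3N (1.5 equiv), CH2Cl2, 0 °C
Reagents that add atoms: triisopropylsilyl trifluoromethanesulfonate (CC(C)[Si](C(C)C)(C(C)C)OS(=O)(=O)C(F)(F)F)
Why: soft enolisation (silyl dienol ether formation): O-silylation of the lactone carbonyl and loss of a C5 proton to Et3N gives the aromatic 2-silyloxyfuran, a process far faster than enolisation of the acetate or deprotonation at the 4-methyl group.

Step 7
Reactants: 13 (S)-16-[4-methyl-2-(triisopropylsilyloxy)furan-3-yl]hexadecan-2-yl acetate
Product: 15 (2S)-16-(5-hydroxy-4-methyl-2-oxo-2,5-dihydrofuran-3-yl)hexadecan-2-yl acetate (both C5 epimers), via silyl oxoenoate 14 (not isolated)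
Conditions: DMDO (1.1 equiv), acetone/CH2Cl2, −78 °C; then Amberlyst-15, acetone/H2O, rt
Reagents that add atoms: dimethyldioxirane (CC1(C)OO1)
Why: dioxirane oxidation of a 2-silyloxyfuran: oxygen is transferred to the electron-rich C4=C5 bond, the epoxide collapses with push from the silyl ketene acetal to silyl ester 14, and mild acid hydrolysis lets the acid–aldehyde close to the lactol, whose new C5 centre forms as both epimers and is erased in step 8.

Step 8
Reactants: 15 (2S)-16-(5-hydroxy-4-methyl-2-oxo-2,5-dihydrofuran-3-yl)hexadecan-2-yl acetate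
Product: 16 (S)-16-(4-methyl-2,5-dioxo-2,5-dihydrofuran-3-yl)hexadecan-2-yl acetate (target)
Conditions: CrO3, H2SO4, acetone, 0 °C
Reagents that add atoms: none
Why: Jones oxidation of the lactol hydroxyl (a masked aldehyde) to the carbonyl turns the γ-hydroxybutenolide into the cyclic anhydride; the acetate and the remote (S)-centre are inert to the cold acidic oxidant.

Compound list
1 | pentadec-1-yne | C#CCCCCCCCCCCCCC | starting material
2 | (S)-2-methyloxirane [(S)-propylene oxide] | C[C@H]1CO1 | starting material
3 | (S)-octadec-4-yn-2-ol | C[C@H](O)CC#CCCCCCCCCCCCCC | intermediate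
4 | (S)-octadec-17-yn-2-ol | C[C@H](O)CCCCCCCCCCCCCCC#C | intermediate
5 | paraformaldehyde, (CH2O)n, used as formaldehyde | C=O | starting material
6 | (S)-nonadec-2-yne-1,18-diol | C[C@H](O)CCCCCCCCCCCCCCC#CCO | intermediate
7 | methylmagnesium bromide | C[Mg]Br | starting material
8 | carbon dioxide | O=C=O | starting material
9 | oxamagnesacycle (not isolated): 3-[(S)-15-(bromomagnesiooxy)hexadecyl]-4-methyl-2,5-dihydro-1,2-oxamagnesole | C[C@H](O[Mg]Br)CCCCCCCCCCCCCCC1=C(C)CO[Mg]1 | intermediate
10 | hydroxy acid (not isolated): (S,Z)-4-hydroxy-2-(15-hydroxyhexadecyl)-3-methylbut-2-enoic acid | C[C@H](O)CCCCCCCCCCCCCC/C(C(=O)O)=C(\C)CO | intermediate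
11 | (S)-3-(15-hydroxyhexadecyl)-4-methylfuran-2(5H)-one | C[C@H](O)CCCCCCCCCCCCCCC1=C(C)COC1=O | intermediate
12 | (S)-16-(4-methyl-2-oxo-2,5-dihydrofuran-3-yl)hexadecan-2-yl acetate | CC(=O)O[C@@H](C)CCCCCCCCCCCCCCC1=C(C)COC1=O | intermediate
13 | (S)-16-[4-methyl-2-(triisopropylsilyloxy)furan-3-yl]hexadecan-2-yl acetate | CC(=O)O[C@@H](C)CCCCCCCCCCCCCCc1c(C)coc1O[Si](C(C)C)(C(C)C)C(C)C | intermediate
14 | silyl oxoenoate (not isolated): triisopropylsilyl (S,Z)-2-(15-acetoxyhexadecyl)-3-methyl-4-oxobut-2-enoate | CC(=O)O[C@@H](C)CCCCCCCCCCCCCC/C(C(=O)O[Si](C(C)C)(C(C)C)C(C)C)=C(\C)C=O | intermediate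
15 | (2S)-16-(5-hydroxy-4-methyl-2-oxo-2,5-dihydrofuran-3-yl)hexadecan-2-yl acetate (C5 epimers) | CC(=O)O[C@@H](C)CCCCCCCCCCCCCCC1=C(C)C(O)OC1=O | intermediate
16 | (S)-16-(4-methyl-2,5-dioxo-2,5-dihydrofuran-3-yl)hexadecan-2-yl acetate | CC(=O)O[C@@H](C)CCCCCCCCCCCCCCC1=C(C)C(=O)OC1=O | target

Total step count: 8
Longest linear sequence: 8 steps (1 or 2 to 16)

Steps most likely to fail

1. Step 4. Methyl transfer from copper to the unactivated, dialkyl-type triple bond may stall, and the vinylmagnesium chelate may be protonated before it meets CO2, so that diol 6 or the uncarboxylated 2-methyl allylic alcohol would be returned. The fallback sets out from 4 and comes back at 16. The dianion of 4 (n-BuLi, 2 equiv, THF, −78 °C) is C-methylated with MeI to (S)-nonadec-17-yn-2-ol F1, which is acetylated (Ac2O, pyridine, DMAP) to (S)-nonadec-17-yn-2-yl acetate F2. Nickel-catalysed reductive double carboxylation of this 2-alkyne (Ni(acac)2 and 2,2'-bipyridine as catalyst, Zn powder, MgBr2, CO2 1 atm, DMF, rt; then aq. HCl) should place both carbonyl carbons across the triple bond through an oxanickelacycle formed at zerovalent nickel. The dialkylmaleic acid then dehydrates spontaneously to 16. This is a known way from internal alkynes to dialkylmaleic anhydrides and needs no carbometalation.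

2. Step 2. The triple bond has to migrate over thirteen positions; incomplete isomerisation would leave internal alkynes and allenes that are hard to separate, and traces of water quench the amide base. The fallback sets out from 2 and comes back at 6. Epoxide 2 is opened with lithium acetylide–ethylenediamine complex (LiC≡CH·H2NCH2CH2NH2, DMSO, rt) to (S)-pent-4-yn-2-ol F3. Its dianion (n-BuLi, 2 equiv, THF/DMPU) is alkylated with an excess of 1,11-dibromoundecane to (S)-16-bromohexadec-4-yn-2-ol F4. Hydrogenation of the triple bond (H2, PtO2, EtOAc) should give (S)-16-bromohexadecan-2-ol F5, and alkylation of dilithiated propargyl alcohol (n-BuLi, THF/DMPU) with F5 delivers 6. The chain is then assembled by two acetylide alkylations and no isomerisation is needed.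

3. Step 7. The silyl dienol ether may hydrolyse back to 12 before it is oxidised, or oxygen may be delivered to the C2=C3 enol ether bond (α-hydroxylation) in place of C4=C5. The fallback sets out from 11 and comes back at 15. Butenolide 11 is reduced with i-Bu2AlH (CH2Cl2, −78 °C) and the lactol dehydrated on acidic work-up to the furan (S)-16-(4-methylfuran-3-yl)hexadecan-2-ol F6, which is acetylated (Ac2O, pyridine, DMAP) to (S)-16-(4-methylfuran-3-yl)hexadecan-2-yl acetate F7. Photooxygenation (O2, tetraphenylporphyrin, visible light, i-Pr2NEt, CH2Cl2, −78 °C) adds singlet oxygen across the furan diene, and base-induced opening of the endoperoxide (Kornblum–DeLaMare type) should give 15 together with its regioisomer (2S)-16-(2-hydroxy-4-methyl-5-oxo-2,5-dihydrofuran-3-yl)hexadecan-2-yl acetate F8. Step 8 oxidises both lactols to the same anhydride 16.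

Further compounds
F1 | step 4 | (S)-nonadec-17-yn-2-ol | C[C@H](O)CCCCCCCCCCCCCCC#CC
F2 | step 4 | (S)-nonadec-17-yn-2-yl acetate | CC(=O)O[C@@H](C)CCCCCCCCCCCCCCC#CC
F3 | step 2 | (S)-pent-4-yn-2-ol | C[C@H](O)CC#C
F4 | step 2 | (S)-16-bromohexadec-4-yn-2-ol | C[C@H](O)CC#CCCCCCCCCCCCBr
F5 | step 2 | (S)-16-bromohexadecan-2-ol | C[C@H](O)CCCCCCCCCCCCCCBr
F6 | step 7 | (S)-16-(4-methylfuran-3-yl)hexadecan-2-ol | C[C@H](O)CCCCCCCCCCCCCCc1cocc1C
F7 | step 7 | (S)-16-(4-methylfuran-3-yl)hexadecan-2-yl acetate | CC(=O)O[C@@H](C)CCCCCCCCCCCCCCc1cocc1C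
F8 | step 7 | (2S)-16-(2-hydroxy-4-methyl-5-oxo-2,5-dihydrofuran-3-yl)hexadecan-2-yl acetate | CC(=O)O[C@@H](C)CCCCCCCCCCCCCCC1=C(C)C(=O)OC1O
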